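**Retrosynthetic overview**
1. GA17 ⇒ oxidative scission of the C19–C20 bond (plus ester and silyl ether cleavage) of bridged cyclopentanone 9, in which C20H2 links the C19 ketone (on C4) to C10.
2. 9 ⇒ ring A olefin saturation of 8 ⇒ Claisen [3,3] shift of cyclic allyl vinyl ether 7, which makes the C10–C20 bond on the α face and gives up the C2–O bond.
3. 7 ⇒ carbonyl methylenation of the 3-deoxy 19,2-lactone 6 ⇒ deoxygenation, allylic lactone transposition and esterification of gibberellic acid (GA3).
4. Ring order: rings A, B, C and D and six of the seven stereocentres are bought in GA3. The only ring made is the temporary C4–C19–C20–C10–C5 cyclopentanone (step 7), which is reopened in step 9.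

Assumption: gibberellic acid (GA3, the bulk fermentation product) is taken as the cheap commercial chiral starting material; atom numbers follow the usual gibberellane numbering (C7 = ring B carboxyl, C19 on C4, C20 on C10, α = face of the C19 carboxyl).

**Route**

Step 1
Reactants: 1 gibberellic acid (GA3)
Product: 2 methyl gibberellate (GA3 7-methyl ester)
Conditions: MeI, K2CO3, acetone, 20 °C
Reagents that add atoms: iodomethane CI
Why: Carboxylate O-alkylation (SN2) esterifies the only free acid (C7) without touching a stereocentre, so that the later organometallic and radical steps see no acidic CO2H.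

Step 2
Reactants: 2 methyl gibberellate
Product: 3 iso-GA3 methyl ester (19,2α-lactone; 1(10)-ene; 3β,13-diol)
Conditions: 0.1 M aq K2CO3–MeOH (1:1), 20 °C, 2 h; then citric acid to pH 3
Reagents that add atoms: none
Why: The weak-alkali allylic lactone transposition of GA3 (a formal SN2′-type 1,3-acyloxy shift, run while the 3β-OH is still free) moves the C19 carboxylate from C10 to C2 on the α face, the only face the 4α-carboxyl can reach, which sets C2 and gives the more substituted 1(10)-olefin; the C10 stereocentre is given up here and rebuilt in step 7, the hindered 7-ester survives, and any ring-opened hydroxy acid relactonises on acidification.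

Step 3
Reactants: 3 iso-GA3 methyl ester
Product: 4 3-O-(phenoxythiocarbonyl) iso-GA3 methyl ester
Conditions: PhOC(S)Cl, pyridine, DMAP (cat.), CH2Cl2, 0→20 °C
Reagents that add atoms: O-phenyl chlorothionoformate S=C(Cl)Oc1ccccc1
Why: DMAP-catalysed thioacylation takes the secondary 3β-OH and leaves the tertiary bridgehead 13-OH, and it is done after step 2 so that the thionocarbonate is no longer allylic and cannot undergo a thiono–thiolo shift.

Step 4
Reactants: 4 3-O-(phenoxythiocarbonyl) iso-GA3 methyl ester
Product: 5 3-deoxy-iso-GA3 methyl ester (19,2α-lactone; 1(10),16-diene; 13-OH)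
Conditions: Bu3SnH (2 equiv, 0.3 M), AIBN (cat.), PhMe, 100 °C
Reagents that add atoms: none
Why: Barton–McCombie deoxygenation, in which the secondary C3 radical is quenched by concentrated stannane before the homoallylic radical can rearrange, a β-acyloxy radical does not fragment, and no stereocentre is formed or touched.

Step 5
Reactants: 5 3-deoxy-iso-GA3 methyl ester
Product: 6 13-O-trimethylsilyl ether of 5
Conditions: TMSCl, imidazole, DMF, 20 °C
Reagents that add atoms: chlorotrimethylsilane C[Si](C)(C)Cl
Why: Silylation of the only remaining hydroxyl removes the acidic proton before the titanium carbene step and adds bulk next to the 16-methylene, and the group falls off in the last step at no cost.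

Step 6
Reactants: 6 13-O-trimethylsilyl ether of 5
Product: 7 cyclic allyl vinyl ether (19-methylidene 19,2α-ether; 13-OTMS; 7-CO2Me)
Conditions: Cp2Ti(μ-Cl)(μ-CH2)AlMe2 (1.3 equiv), pyridine, THF–PhMe, −40→0 °C; 15% aq NaOH; basic Al2O3
Reagents that add atoms: Tebbe reagent Cp2Ti(μ-Cl)(μ-CH2)AlMe2 C[Al](C)C[Ti](Cl)(C1C=CC=C1)C1C=CC=C1
Why: Tebbe carbonyl methylenation through an oxatitanacyclobutane, in which the exposed bridged γ-lactone carbonyl (the one hydroxide opens at room temperature) is expected to react before the buried 7-ester (which needs hot alkali), and the enol ether cannot isomerise into the ring because C4 is quaternary.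

Step 7
Reactants: 7 cyclic allyl vinyl ether
Product: 8 bridged ketone (C20H2 between the C19 ketone and C10; 1(2)- and 16-enes; 13-OTMS; 7-CO2Me)
Conditions: PhMe (degassed, base-washed sealed tube), 170 °C, 6 h
Reagents that add atoms: none
Why: Claisen [3,3]-sigmatropic rearrangement of CH2=C19–O–C2–C1=C10, in which the axial C2–O bond is aligned with the ring A π bond and the bicyclic frame holds the methylidene carbon over C10 on the α face in a boat-like array, so the shift is suprafacial, C20 ends up cis to C19, and the quaternary C10 stereocentre is rebuilt under control of C4, driven by C=O formation.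

Step 8
Reactants: 8 bridged ketone
Product: 9 1,2-dihydro bridged ketone (ring A saturated; 16-ene kept)
Conditions: H2 (1 atm, 1.0 equiv by burette), 5% Pd/CaCO3, EtOAc–pyridine (9:1), 0 °C
Reagents that add atoms: none
Why: Partial catalytic hydrogenation on a pyridine-moderated palladium surface, where the strained cis-disubstituted olefin of the bicyclo[3.2.1]octene should be taken up before the 16-methylene that sits beside the bridgehead OSiMe3, pyridine curbs olefin migration, and no stereocentre is created.

Step 9
Reactants: 9 1,2-dihydro bridged ketone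
Product: 12 GA17, via bridged diketone 10 (not isolated), via silylated diacid monoester 11 (not isolated)
Conditions: KOt-Bu (6 equiv), O2 (1 atm), t-BuOH–DME, 25 °C; then 30% H2O2, 2 M aq KOH, 0→25 °C; then 75 °C, 12 h; 1 M HCl to pH 3
Reagents that add atoms: dioxygen O=O; hydrogen peroxide OO; potassium hydroxide [K+].[OH-]
Why: Base-mediated enolate autoxidation at C20, the only enolisable ketone position, gives the α-hydroperoxide that collapses (Kornblum–DeLaMare) to the non-enolisable 1,2-diketone, alkaline H2O2 then cleaves C19–C20 in a Baeyer–Villiger-type scission to the 19,20-dicarboxylate (as camphorquinone gives camphoric acid), and hot KOH saponifies the 7-ester and removes the silyl ether, with C4 and C10 untouched and C6 already in its thermodynamically preferred configuration.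

**Compound list**
1 | gibberellic acid (GA3): 3β,13-dihydroxy-1,16-diene with 19,10α-lactone and free C7 acid | C=C1C[C@]23C[C@@]1(O)CC[C@H]2[C@]14C=C[C@H](O)[C@@](C)(C(=O)O4)[C@H]1[C@@H]3C(=O)O | starting material
2 | methyl gibberellate (GA3 7-methyl ester) | C=C1C[C@]23C[C@@]1(O)CC[C@H]2[C@]14C=C[C@H](O)[C@@](C)(C(=O)O4)[C@H]1[C@@H]3C(=O)OC | intermediate
3 | iso-GA3 methyl ester: C19 carboxyl lactonised onto C2 (α face), 1(10)- and 16-enes, 3β-OH, 13-OH, 7-CO2Me | C=C1C[C@]23C[C@@]1(O)CC[C@H]2C1=C[C@@H]4[C@H](O)[C@@](C)(C(=O)O4)[C@H]1[C@@H]3C(=O)OC | intermediate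
4 | 3-O-(phenoxythiocarbonyl) derivative of 3 | C=C1C[C@]23C[C@@]1(O)CC[C@H]2C1=C[C@@H]4[C@H](OC(=S)Oc5ccccc5)[C@@](C)(C(=O)O4)[C@H]1[C@@H]3C(=O)OC | intermediate
5 | 3-deoxy-iso-GA3 methyl ester: 19,2α-lactone, 1(10),16-diene, 13-OH, 7-CO2Me | C=C1C[C@]23C[C@@]1(O)CC[C@H]2C1=C[C@@H]4C[C@@](C)(C(=O)O4)[C@H]1[C@@H]3C(=O)OC | intermediate
6 | 13-O-trimethylsilyl ether of 5 | C=C1C[C@]23C[C@@]1(O[Si](C)(C)C)CC[C@H]2C1=C[C@@H]4C[C@@](C)(C(=O)O4)[C@H]1[C@@H]3C(=O)OC | intermediate
7 | cyclic allyl vinyl ether: C19(=CH2)–O–C2 (α), 1(10),16-diene, 13-OTMS, 7-CO2Me | C=C1C[C@]23C[C@@]1(O[Si](C)(C)C)CC[C@H]2C1=C[C@@H]4C[C@@](C)(C(=C)O4)[C@H]1[C@@H]3C(=O)OC | intermediate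
8 | bridged ketone: C20H2 joins C10 (α face) to the C19 ketone on C4 (19-oxo-19,20-cyclogibberellane), 1(2)- and 16-enes, 13-OTMS, 7-CO2Me | C=C1C[C@]23C[C@@]1(O[Si](C)(C)C)CC[C@H]2[C@]14C=CC[C@@](C)(C(=O)C4)[C@H]1[C@@H]3C(=O)OC | intermediate
9 | 1,2-dihydro derivative of 8 (ring A saturated, 16-ene kept) | C=C1C[C@]23C[C@@]1(O[Si](C)(C)C)CC[C@H]2[C@]14CCC[C@@](C)(C(=O)C4)[C@H]1[C@@H]3C(=O)OC | intermediate
10 | bridged 19,20-diketone of 9 (formed in the flask in step 9) | C=C1C[C@]23C[C@@]1(O[Si](C)(C)C)CC[C@H]2[C@]14CCC[C@@](C)(C(=O)C4=O)[C@H]1[C@@H]3C(=O)OC | intermediate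
11 | 13-O-trimethylsilyl GA17 7-methyl ester (19,20-diacid; formed in the flask in step 9) | C=C1C[C@]23C[C@@]1(O[Si](C)(C)C)CC[C@H]2[C@]1(C(=O)O)CCC[C@@](C)(C(=O)O)[C@H]1[C@@H]3C(=O)OC | intermediate
12 | GA17: 13-hydroxy-16-ene gibberellin with free C7 acid, 4α-CO2H (C19) and 10α-CO2H (C20), ring configurations as in GA3 | C=C1C[C@]23C[C@@]1(O)CC[C@H]2[C@]1(C(=O)O)CCC[C@@](C)(C(=O)O)[C@H]1[C@@H]3C(=O)O | target

**Step count and risks**
Total steps: 9. Longest linear sequence: 9 (fully linear from GA3).

The three steps most likely to fail: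

Step 7 (Claisen shift in the bridged enol ether). The boat-locked thermal shift may stall, or 7 may decompose first. The fallback sets out from 7. Treatment with i-Bu3Al (3 equiv, CH2Cl2, −78→20 °C) drives the same oxygen-to-carbon allyl shift through an aluminium-bound, ion-pair-like pathway at low temperature and reduces the new ketone in the same pot, giving the bridged C19 carbinol F1 (either C19 epimer). Oxidation with Dess–Martin periodinane (NaHCO3, CH2Cl2) then comes back to the route at 8.

Step 8 (ring A olefin against the 16-methylene). If hydrogen uptake is not selective, the 16-ene is masked first. The fallback sets out from 8. K2CO3 in MeOH removes the silyl ether to give the 13-hydroxy dienone F2. VO(acac)2 (cat.) and t-BuOOH in CH2Cl2 epoxidise only the olefin of the tertiary allylic alcohol, giving the 16,17-epoxide F3. H2 over Pd/C in EtOAc then saturates ring A without competition to give the saturated epoxy ketone F4. Deoxygenation with the trivalent titanium reagent Cp2TiCl (from Cp2TiCl2 and Zn, THF) restores the 16-methylene in the 13-hydroxy ketone F5; the bridgehead carbinol cannot eliminate. Resilylation (TMSCl, imidazole, DMF) comes back to the route at 9.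

Step 6 (lactone against 7-ester in the methylenation, and survival of the enol ether). If the titanium carbene also attacks the ester, or the aluminium by-products destroy 7, the enol ether is made by addition and elimination instead. The fallback sets out from 6. MeLi (1.05 equiv, THF, −78 °C) adds once to the lactone carbonyl, the same carbonyl that hydroxide opens in preference to the 7-ester, to give the 19-methyl lactol F6. Dehydration with MsCl, Et3N and DMAP (cat.) in CH2Cl2 at 0 °C can only place the double bond exocyclic, since C4 is quaternary, and comes back to the route at 7.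

**Further compounds**
F1 | step 7 | bridged C19 carbinol (reduced form of 8, C19 configuration not fixed) | C=C1C[C@]23C[C@@]1(O[Si](C)(C)C)CC[C@H]2[C@]14C=CC[C@@](C)(C(O)C4)[C@H]1[C@@H]3C(=O)OC
F2 | step 8 | 13-hydroxy dienone (8 without the silyl group) | C=C1C[C@]23C[C@@]1(O)CC[C@H]2[C@]14C=CC[C@@](C)(C(=O)C4)[C@H]1[C@@H]3C(=O)OC
F3 | step 8 | 16,17-epoxide of F2 (C16 configuration not fixed) | C1OC12C[C@]34C[C@@]2(O)CC[C@H]3[C@]25C=CC[C@@](C)(C(=O)C5)[C@H]2[C@@H]4C(=O)OC
F4 | step 8 | 1,2-dihydro derivative of F3 (saturated epoxy ketone) | C1OC12C[C@]34C[C@@]2(O)CC[C@H]3[C@]25CCC[C@@](C)(C(=O)C5)[C@H]2[C@@H]4C(=O)OC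
F5 | step 8 | 13-hydroxy saturated ketone (9 without the silyl group) | C=C1C[C@]23C[C@@]1(O)CC[C@H]2[C@]14CCC[C@@](C)(C(=O)C4)[C@H]1[C@@H]3C(=O)OC
F6 | step 6 | 19-methyl lactol of 6 (C19 configuration not fixed) | C=C1C[C@]23C[C@@]1(O[Si](C)(C)C)CC[C@H]2C1=C[C@@H]4C[C@@](C)(C(C)(O)O4)[C@H]1[C@@H]3C(=O)OC
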